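**Plan**

1. Numbering: furanone O1, C2–C5; cyclohexanone C1'–C6' (C1' bears the furanone, C2' the hexenoyl group, C4' the ketone, C5' the propenyl group). Retrosynthesis cuts the furanone C3–C4 bond first (enolate C-acylation). The precursor holds the C4 carboxyl on the enol oxygen of the side-chain ketone as a six-membered enol lactone (temporary ring B).
2. Further cuts: the C2'–acyl bond (conjugate addition of an acyl radical), the C5'–propenyl bond (enolate alkenylation) and the C5–C1' bond (pyruvate aldol), back to 3-ethoxycyclohex-2-enone.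
3. Forward: the carbocycle (ring A) is bought and decorated by aldol, carbonyl transposition, alkenylation, O-propionylation and acylation. Ring B is then closed by enol lactonisation and opened again in the step that closes the tetronic acid (ring C).
4. Enabling feature: C4 and the side-chain ketone carbon are 1,5-related through C5, C1' and C2'. The C4 carboxyl therefore reaches the ketone enol oxygen in a six-membered ring, while the propionate on the C5 oxygen sits 5-exo to that carbonyl; attack there releases the ketone as a regiodefined enolate.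
5. Stereochemistry: quaternary C5 (R) and C1' (S) come from one catalytic asymmetric pyruvate aldol (ligand-controlled face, syn-selective open transition state). C2' (R, cis) and C5' (S) are set last by kinetic protonation anti to the tetronate; C5' is also the thermodynamic epimer. Both (E) alkenes come from (E) building blocks.

Key step: step 10

Remark: tert-butyl pyruvate, (E)-1-bromoprop-1-ene and (E)-5-bromopent-2-ene are assumed to be purchasable as single geometric isomers; the target is taken as the 4-hydroxy (enol) tautomer drawn.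

**Step 1**
Reactants: 1 3-ethoxycyclohex-2-en-1-one
Product: 2 1-ethoxy-3-(trimethylsilyloxy)cyclohexa-1,3-diene
Conditions: LDA, THF, −78 °C; then TMSCl, −78 °C → rt
Reagents that add atoms: chlorotrimethylsilane C[Si](C)(C)Cl
Why: Kinetic deprotonation of the vinylogous ester at its α'-carbon and O-silylation should give the cross-conjugated, Danishefsky-type dienol silane (regiodefined silyl enol ether formation); no stereocenter is formed.

**Step 2**
Reactants: 2 1-ethoxy-3-(trimethylsilyloxy)cyclohexa-1,3-diene; 3 tert-butyl 2-oxopropanoate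
Product: 5 tert-butyl (2R)-2-[(1R)-4-ethoxy-2-oxocyclohex-3-en-1-yl]-2-hydroxypropanoate, via trimethylsilyl ether of the aldol adduct 4 (not isolated)
Conditions: Cu(OTf)2 (10 mol %), (R,R)-t-Bu-box (11 mol %), THF, −78 °C; then citric acid, MeOH–H2O, 0 °C
Reagents that add atoms: none
Why: Catalytic enantioselective Mukaiyama aldol addition to pyruvate chelated on divalent copper: the tert-butyl groups of the bis(oxazoline) screen one face of the chelate, so the terminal dienol-silane carbon should add to the open face and set the tertiary carbinol as (R) (ligand antipode chosen on the established sense of pyruvate aldol additions), while the open antiperiplanar transition state that is syn-selective for substituted enol silanes should place the ring methylene syn to the new oxygen and set the ring carbon as (1R), silyl transfer turning the catalyst over before the silyl ether is cleaved on work-up.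

**Step 3**
Reactants: 5 tert-butyl (2R)-2-[(1R)-4-ethoxy-2-oxocyclohex-3-en-1-yl]-2-hydroxypropanoate
Product: 7 tert-butyl (2R)-2-hydroxy-2-[(1S)-4-oxocyclohex-2-en-1-yl]propanoate, via allylic alcohol 6 (not isolated)
Conditions: NaBH4, CeCl3·7H2O, MeOH, −20 °C; then 1 M HCl, THF, 0 °C
Reagents that add atoms: water O
Why: Luche 1,2-reduction of the vinylogous-ester carbonyl, then acid-promoted loss of the allylic hydroxyl and hydrolysis of the enol ether (Stork–Danheiser transposition), should move the carbonyl to the former ethoxy carbon and leave the ring stereocenter untouched (its descriptor becomes S only because the ring priorities change).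

**Step 4**
Reactants: 7 tert-butyl (2R)-2-hydroxy-2-[(1S)-4-oxocyclohex-2-en-1-yl]propanoate; 8 (E)-1-bromoprop-1-ene
Product: 9 tert-butyl (2R)-2-hydroxy-2-[(1S,5S)-4-oxo-5-[(1E)-prop-1-en-1-yl]cyclohex-2-en-1-yl]propanoate
Conditions: LiHMDS (3.3 equiv), THF, −78 °C; Pd2(dba)3 (2.5 mol %), P(t-Bu)3·HBF4 (10 mol %), 8 (1.3 equiv), toluene, −78 °C → rt; AcOH, −78 °C
Reagents that add atoms: none
Why: Palladium-catalysed α-alkenylation of a ketone enolate: excess base forms the alkoxide and the kinetic cross-conjugated α'-enolate (which also protects the vinylogous aldol unit against retro-aldol cleavage), oxidative addition of 8 to zerovalent palladium and reductive elimination should join C5 to the propenyl group with retention of the (E) geometry, and protonation of the product dienolate at its α-carbon should leave this readily enolised centre cis to the C1 substituent (both pseudo-equatorial), a configuration that is renewed in step 10 in any case.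

**Step 5**
Reactants: 9 tert-butyl (2R)-2-hydroxy-2-[(1S,5S)-4-oxo-5-[(1E)-prop-1-en-1-yl]cyclohex-2-en-1-yl]propanoate; 10 propanoic anhydride
Product: 11 tert-butyl (2R)-2-[(1S,5S)-4-oxo-5-[(1E)-prop-1-en-1-yl]cyclohex-2-en-1-yl]-2-(propanoyloxy)propanoate
Conditions: Sc(OTf)3 (2 mol %), MeCN, −20 °C
Reagents that add atoms: none
Why: Lewis-acid-catalysed acylation of a hindered tertiary α-hydroxy ester with an anhydride should install the propionate under non-basic conditions that leave the β,γ-unsaturated ketone in place; no stereocenter is touched.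

**Step 6**
Reactants: 12 (E)-5-bromopent-2-ene; 13 diethyl oxalate
Product: 15 ethyl (5E)-2-oxohept-5-enoate, via (E)-pent-3-en-1-ylmagnesium bromide 14 (not isolated)
Conditions: Mg, THF, 0 °C → rt; added to 13 (2 equiv), Et2O, −78 °C; 1 M HCl
Reagents that add atoms: none
Why: Mono-addition of a Grignard reagent to excess diethyl oxalate at low temperature (the magnesium hemiketal resists a second addition) is the standard entry to α-keto esters; the (E) alkene is carried through.

**Step 7**
Reactants: 15 ethyl (5E)-2-oxohept-5-enoate
Product: 16 (5E)-2-oxohept-5-enoic acid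
Conditions: LiOH, THF–H2O, 0 °C; then 1 M HCl
Reagents that add atoms: lithium hydroxide [Li+].[OH-]
Why: Saponification of the activated α-keto ester should be fast under mild conditions; no stereocenter is involved.

**Step 8**
Reactants: 11 tert-butyl (2R)-2-[(1S,5S)-4-oxo-5-[(1E)-prop-1-en-1-yl]cyclohex-2-en-1-yl]-2-(propanoyloxy)propanoate; 16 (5E)-2-oxohept-5-enoic acid
Product: 17 tert-butyl (2R)-2-[(1S,2S,5S)-2-[(4E)-hex-4-enoyl]-4-oxo-5-[(1E)-prop-1-en-1-yl]cyclohexyl]-2-(propanoyloxy)propanoate
Conditions: 16 (1.5 equiv), Ir[dF(CF3)ppy]2(dtbbpy)PF6 (1 mol %), K2HPO4, DMF, blue LEDs, rt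
Reagents that add atoms: none
Why: Photoredox decarboxylative conjugate acylation (Giese-type addition): oxidation of the α-keto carboxylate by the excited iridium complex should release CO2 and a nucleophilic acyl radical that adds to the enone β-carbon anti to the bulky C1 substituent, the α-keto radical then being reduced and protonated; the near-neutral medium spares the acidic C5 proton, and the new C2 centre (expected trans) does not matter because step 9 erases it.

**Step 9**
Reactants: 17 tert-butyl (2R)-2-[(1S,2S,5S)-2-[(4E)-hex-4-enoyl]-4-oxo-5-[(1E)-prop-1-en-1-yl]cyclohexyl]-2-(propanoyloxy)propanoate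
Product: 19 (4R,4aS,6S)-4-methyl-3,7-dioxo-1-[(3E)-pent-3-en-1-yl]-6-[(1E)-prop-1-en-1-yl]-4,4a,5,6,7,8-hexahydro-3H-isochromen-4-yl propanoate, via carboxylic acid 18 (not isolated)
Conditions: TFA, CH2Cl2, 0 °C; evaporation; TFAA, CH2Cl2, 0 °C → rt
Reagents that add atoms: none
Why: Acidolysis of the tert-butyl ester and activation of the acid as its mixed trifluoroacetic anhydride should give the six-membered enol lactone by O-acylation of the 1,5-related side-chain ketone (enol lactonisation), the double bond forming towards the more substituted ring carbon as is usual for endocyclic enol δ-lactones; this erases the C2 stereocenter and masks both acid and ketone.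

**Step 10**
Reactants: 19 (4R,4aS,6S)-4-methyl-3,7-dioxo-1-[(3E)-pent-3-en-1-yl]-6-[(1E)-prop-1-en-1-yl]-4,4a,5,6,7,8-hexahydro-3H-isochromen-4-yl propanoate
Product: 21 (5R)-5-[(1S,2R,5S)-2-[(4E)-hex-4-enoyl]-4-oxo-5-[(1E)-prop-1-en-1-yl]cyclohexyl]-4-hydroxy-3,5-dimethylfuran-2(5H)-one, via trilithium salt of the ring-opened tetronate 20 (not isolated)
Conditions: 19 added slowly to LiHMDS (3.3 equiv), THF, −78 °C; then AcOH (6 equiv) in THF, −78 °C → 0 °C; pH 4 buffer
Reagents that add atoms: none
Why: Proposed new method: the first equivalent of base stores the ring ketone as its lithium dienolate and the second forms the propionate enolate, whose α-carbon (future C3) attacks the enol-lactone carbonyl (future C4) in a 5-exo-trig Dieckmann closure; collapse of the tetrahedral intermediate opens ring B by expelling the side-chain ketone as its regiodefined lithium enolate, and the third equivalent removes the acidic C3 proton, which makes the acyl transfer irreversible. The closest known reaction type is the Lacey–Dieckmann cyclisation of α-acyloxy esters to tetronic acids; the new element is an enol δ-lactone as acyl acceptor and leaving group, argued from the known acyl-donor ability of enol esters. Quaternary C5 and C1' are untouched; C2' is created on the quench, when the exocyclic enolate, whose neighbouring tetronate is pushed axial by allylic 1,3-strain, is protonated from the opposite face to give the cis (kinetic) ketone, and C5' is re-protonated at its α-carbon anti to the same axial group, which is also its thermodynamic cis-1,3 arrangement. The step needs chemoselective enolisation and no proton return from the new tetronic acid: once the ring ketone is an enolate the propionate CH2 is the only acidic site, the side-chain ketone is masked in the lactone and cannot take part in aldol reactions, and inverse addition to excess base at −78 °C keeps all three sites deprotonated until the quench. The event is a net isomerisation that forms the heterocycle, unveils the 1,4-diketone and sets the epimerisable cis relationship last.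

**Compound list**

1 | 3-ethoxycyclohex-2-en-1-one | CCOC1=CC(=O)CCC1 | starting material
2 | 1-ethoxy-3-(trimethylsilyloxy)cyclohexa-1,3-diene | CCOC1=CC(O[Si](C)(C)C)=CCC1 | intermediate
3 | tert-butyl 2-oxopropanoate | CC(=O)C(=O)OC(C)(C)C | starting material
4 | tert-butyl (2R)-2-[(1R)-4-ethoxy-2-oxocyclohex-3-en-1-yl]-2-(trimethylsilyloxy)propanoate | O=C1C=C(OCC)CC[C@@H]1[C@@](C)(O[Si](C)(C)C)C(=O)OC(C)(C)C | intermediate
5 | tert-butyl (2R)-2-[(1R)-4-ethoxy-2-oxocyclohex-3-en-1-yl]-2-hydroxypropanoate | O=C1C=C(OCC)CC[C@@H]1[C@@](C)(O)C(=O)OC(C)(C)C | intermediate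
6 | tert-butyl (2R)-2-[(1S,2RS)-4-ethoxy-2-hydroxycyclohex-3-en-1-yl]-2-hydroxypropanoate | OC1C=C(OCC)CC[C@@H]1[C@@](C)(O)C(=O)OC(C)(C)C | intermediate
7 | tert-butyl (2R)-2-hydroxy-2-[(1S)-4-oxocyclohex-2-en-1-yl]propanoate | C1=CC(=O)CC[C@@H]1[C@@](C)(O)C(=O)OC(C)(C)C | intermediate
8 | (E)-1-bromoprop-1-ene | C/C=C/Br | starting material
9 | tert-butyl (2R)-2-hydroxy-2-[(1S,5S)-4-oxo-5-[(1E)-prop-1-en-1-yl]cyclohex-2-en-1-yl]propanoate | C1=CC(=O)[C@H](/C=C/C)C[C@@H]1[C@@](C)(O)C(=O)OC(C)(C)C | intermediate
10 | propanoic anhydride | CCC(=O)OC(=O)CC | starting material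
11 | tert-butyl (2R)-2-[(1S,5S)-4-oxo-5-[(1E)-prop-1-en-1-yl]cyclohex-2-en-1-yl]-2-(propanoyloxy)propanoate | C1=CC(=O)[C@H](/C=C/C)C[C@@H]1[C@@](C)(OC(=O)CC)C(=O)OC(C)(C)C | intermediate
12 | (E)-5-bromopent-2-ene | C/C=C/CCBr | starting material
13 | diethyl oxalate | CCOC(=O)C(=O)OCC | starting material
14 | (E)-pent-3-en-1-ylmagnesium bromide | C/C=C/CC[Mg]Br | intermediate
15 | ethyl (5E)-2-oxohept-5-enoate | C/C=C/CCC(=O)C(=O)OCC | intermediate
16 | (5E)-2-oxohept-5-enoic acid | C/C=C/CCC(=O)C(=O)O | intermediate
17 | tert-butyl (2R)-2-[(1S,2S,5S)-2-[(4E)-hex-4-enoyl]-4-oxo-5-[(1E)-prop-1-en-1-yl]cyclohexyl]-2-(propanoyloxy)propanoate | C/C=C/CCC(=O)[C@H]1CC(=O)[C@H](/C=C/C)C[C@@H]1[C@@](C)(OC(=O)CC)C(=O)OC(C)(C)C | intermediate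
18 | (2R)-2-[(1S,2S,5S)-2-[(4E)-hex-4-enoyl]-4-oxo-5-[(1E)-prop-1-en-1-yl]cyclohexyl]-2-(propanoyloxy)propanoic acid | C/C=C/CCC(=O)[C@H]1CC(=O)[C@H](/C=C/C)C[C@@H]1[C@@](C)(OC(=O)CC)C(=O)O | intermediate
19 | (4R,4aS,6S)-4-methyl-3,7-dioxo-1-[(3E)-pent-3-en-1-yl]-6-[(1E)-prop-1-en-1-yl]-4,4a,5,6,7,8-hexahydro-3H-isochromen-4-yl propanoate | C/C=C/CCC1=C2CC(=O)[C@H](/C=C/C)C[C@@H]2[C@@](C)(OC(=O)CC)C(=O)O1 | intermediate
20 | trilithium tetronate bis(enolate) of 21 | [Li+].[Li+].[Li+].C/C=C/CCC([O-])=C1CC([O-])=C(/C=C/C)C[C@@H]1[C@@]1(C)OC(=O)C(C)=C1[O-] | intermediate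
21 | (5R)-5-[(1S,2R,5S)-2-[(4E)-hex-4-enoyl]-4-oxo-5-[(1E)-prop-1-en-1-yl]cyclohexyl]-4-hydroxy-3,5-dimethylfuran-2(5H)-one | C/C=C/CCC(=O)[C@@H]1CC(=O)[C@H](/C=C/C)C[C@@H]1[C@@]1(C)OC(=O)C(C)=C1O | target

**Step count and risks**

Total step count: 10. Longest linear sequence: 8 steps (1 → 2 → 5 → 7 → 9 → 11 → 17 → 19 → 21; steps 6 and 7 form the side branch).

Step 10. What may go wrong: the freshly formed tetronic acid could return its proton to the expelled enolate before the external base acts, which would erode the cis selectivity; the spectator ring enolate could also be acylated. The fallback uses known reactions, sets out from 19 and returns at 21. Acid-catalysed methanolysis of the enol lactone (MeOH, camphorsulfonic acid, 0 °C), with ketonisation of the released enol anti to the neighbouring quaternary group, should give methyl (2R)-2-[(1S,2R,5S)-2-[(4E)-hex-4-enoyl]-4-oxo-5-[(1E)-prop-1-en-1-yl]cyclohexyl]-2-(propanoyloxy)propanoate F1. A conventional Lacey–Dieckmann cyclisation of this methyl ester (LiHMDS, 4.4 equiv, THF, −78 → −20 °C) would follow, with both ketones held as enolates and the side-chain ketone deprotonated at its less hindered methylene so that C2' is kept. An acetic acid quench would then give 21.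

Step 4. What may go wrong: a second alkenylation of the product dienolate, or base-induced migration of the new double bond into conjugation. The fallback sets out from 7 and returns at 9. Kinetic bis-silylation (LDA, TMSCl, −78 °C) and bromination of the dienol silane with NBS, followed by mild acidic work-up, should give tert-butyl (2R)-2-[(1S,5RS)-5-bromo-4-oxocyclohex-2-en-1-yl]-2-hydroxypropanoate F2. This α-bromo ketone would be joined to (E)-prop-1-enylzinc chloride by a nickel-catalysed Negishi coupling (NiCl2·glyme, 2,2'-bipyridine, THF, 0 °C). That coupling proceeds through a radical at the ketone α-carbon under non-basic conditions and should give 9 without isomerisation.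

Step 2. What may go wrong: poor simple diastereoselection if a cycloaddition-like transition state competes with the open one. The fallback sets the two centres in separate catalyst-controlled steps; it sets out from 3 and returns at 7. The same copper bis(oxazoline) catalyst with 1-(tert-butylsulfanyl)-1-(trimethylsilyloxy)ethene and acidic work-up should give tert-butyl (2R)-4-(tert-butylsulfanyl)-2-hydroxy-2-methyl-4-oxobutanoate F3. Silylation (TESOTf, 2,6-lutidine) would give tert-butyl (2R)-4-(tert-butylsulfanyl)-2-methyl-4-oxo-2-(triethylsilyloxy)butanoate F4. Fukuyama reduction (Et3SiH, Pd/C) would give the aldehyde tert-butyl (2R)-2-methyl-4-oxo-2-(triethylsilyloxy)butanoate F5. Enamine-catalysed Michael addition to but-3-en-2-one (diphenylprolinol trimethylsilyl ether, antipode chosen for the (S) ring centre) would give tert-butyl (2R,3R)-3-formyl-2-methyl-6-oxo-2-(triethylsilyloxy)heptanoate F6. Aldol condensation (Robinson annulation, pTsOH, toluene) would give tert-butyl (2R)-2-[(1S)-4-oxocyclohex-2-en-1-yl]-2-(triethylsilyloxy)propanoate F7, and HF·pyridine would release 7.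

**Further compounds**

F1 | step 10 | methyl (2R)-2-[(1S,2R,5S)-2-[(4E)-hex-4-enoyl]-4-oxo-5-[(1E)-prop-1-en-1-yl]cyclohexyl]-2-(propanoyloxy)propanoate | C/C=C/CCC(=O)[C@@H]1CC(=O)[C@H](/C=C/C)C[C@@H]1[C@@](C)(OC(=O)CC)C(=O)OC
F2 | step 4 | tert-butyl (2R)-2-[(1S,5RS)-5-bromo-4-oxocyclohex-2-en-1-yl]-2-hydroxypropanoate | C1=CC(=O)C(Br)C[C@@H]1[C@@](C)(O)C(=O)OC(C)(C)C
F3 | step 2 | tert-butyl (2R)-4-(tert-butylsulfanyl)-2-hydroxy-2-methyl-4-oxobutanoate | CC(C)(C)SC(=O)C[C@@](C)(O)C(=O)OC(C)(C)C
F4 | step 2 | tert-butyl (2R)-4-(tert-butylsulfanyl)-2-methyl-4-oxo-2-(triethylsilyloxy)butanoate | CC(C)(C)SC(=O)C[C@@](C)(O[Si](CC)(CC)CC)C(=O)OC(C)(C)C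
F5 | step 2 | tert-butyl (2R)-2-methyl-4-oxo-2-(triethylsilyloxy)butanoate | O=CC[C@@](C)(O[Si](CC)(CC)CC)C(=O)OC(C)(C)C
F6 | step 2 | tert-butyl (2R,3R)-3-formyl-2-methyl-6-oxo-2-(triethylsilyloxy)heptanoate | O=C[C@H](CCC(C)=O)[C@@](C)(O[Si](CC)(CC)CC)C(=O)OC(C)(C)C
F7 | step 2 | tert-butyl (2R)-2-[(1S)-4-oxocyclohex-2-en-1-yl]-2-(triethylsilyloxy)propanoate | C1=CC(=O)CC[C@@H]1[C@@](C)(O[Si](CC)(CC)CC)C(=O)OC(C)(C)C
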